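The numbers in the tables come from a simulation with constants of no real substance.

The north run, made earlier with a richer charge, showed me a whole curve: target stood at 29.8% at 1.67 h, then sank to 25.5% by 6.00 h. The flask asked about is the north-west run carried on, so I read its future as a ladder of times.

| flask | starting material | protic impurity | enzyme | remark | time |
|---|---|---|---|---|---|
| north-west | 0.082 M (fed, over 4.0 min) | 1.64 mM | 8.2 µM | the very flask that is asked about, followed so far; the fed solution adds 0.50 times the starting volume |  |
| north | 0.12 M (fed, over 4.0 min) | 1.64 mM | 8.2 µM | run made earlier; the fed solution adds 0.50 times the starting volume |  |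
| flask | 0.082 M (fed, over 4.0 min) | 1.64 mM | 8.2 µM | the fed solution adds 0.50 times the starting volume | 8.0 h |

| run | time / h | target / % |
|---|---|---|
| north-west | 0.417 | 17.7 |
| north-west | 0.500 | 21.1 |
| north-west | 0.667 | 25.9 |
| north-west | 1.00 | 27.2 |
| north-west | 1.33 | 28.0 |
| north-west | 2.00 | 27.9 |
| north-west | 2.50 | 26.7 |
| north | 0.417 | 19.6 |
| north | 0.667 | 23.4 |
| north | 1.00 | 29.1 |
| north | 1.67 | 29.8 |
| north | 2.50 | 27.8 |
| north | 4.00 | 26.2 |
| north | 6.00 | 25.5 |

(readings scatter by 1 percentage point)

- amounts are per litre of the starting volume; all of the dose is in the solution fed
- steps under discussion: starting material + enzyme <-> complex; complex <-> enzyme + target; target + enzyme <-> isomer of the product + enzyme; starting material + protic impurity -> quenched substrate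

- time, not beyond 8.0 h, at which the flask holds most target
- the amount of target, in percent of the starting material charged, at that time

1. The feed came first. It lasted 4.0 min, shorter than the wait to the first north-west reading at 0.417 h, so I took the north-west flask as fully charged from the start.

2. The protic impurity came next. It amounted to 0.0200 of the charge in the north-west flask, so I expected it to quench no more than that fraction, which is less than the target at the first reading.

3. Then came the rise. North-west target climbed from 17.7% to 25.9% by 0.667 h, so making target was still well ahead of losing it.

4. Then came the crossing. The north-west readings stopped climbing between 1.33 h and 2.00 h, at 28.0% and 27.9%. I placed the top of the north-west flask there, as a reading, where the gain in target had stopped showing above the scatter.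

5. The last rung was the late sag. The north readings at 4.00 h and 6.00 h differed by 0.7 percentage points, less than the scatter. I therefore named the keep fraction, late target over top target, read from the north run as 0.856. Carried to the north-west flask, it gave about 24.0% of the charge as target at 8.0 h.

The forecast put the top at 1.5 h with 28.1%, and said “The maximum is broad, so its time is poorly fixed”.

The flask reached 28.8% at 1.59 h.

    starting material + enzyme ⇌ complex (K = 2.80 M⁻¹, k = 30000 M⁻¹ s⁻¹)
    complex ⇌ enzyme + target (K = 0.240 M, k = 16.0 s⁻¹)
    target + enzyme ⇌ isomer of the product + enzyme, rate k3*[enzyme]*[target] forward; the back reaction follows from the equilibrium constant (K = 1.30, k = 30.0 M⁻¹ s⁻¹)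
    starting material + protic impurity → quenched substrate (k = 0.640 M⁻¹ s⁻¹)

By the end of the feed at 0.0667 h, the flask held quenched substrate at 1.98% of the charge, with protic impurity at 1.06% of its own charge. Starting material then went on through the complex to target while target turned into isomer of the product, which stood at 14.7% at the best time and 33.0% at 8.00 h. Target in the flask ended at 26.0%, a keep fraction of 0.903 against the 0.856 read from the north run. The neighbour flask, read at 15 h, reached 28.8% and held 25.9%, a keep fraction of 0.899.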